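(Readings and results are calculated from invented constants; scatter was added.)

I decided to reckon one exponent instead of following the flask through time, and to take the chain length from it.

| setting | Saturday's | Tuesday's | Thursday's | epsilon | beta |
|---|---|---|---|---|---|
| free monomer | 0.50 mM (fed, over 8.0 s) | 0.50 mM (fed, over 8.0 s) | 0.25 mM (fed, over 8.0 s) | 0.50 mM (fed, over 8.0 s) | 0.50 mM (fed, over 8.0 s) |
| initiator | 0.13 mol% | 0.3 mol% | 0.2 mol% | 0.2 mol% | 0.2 mol% |
| remark | run made earlier; the fed solution adds 1.0 times the starting volume | run made earlier; the fed solution adds 1.0 times the starting volume | run made earlier; the fed solution adds 1.0 times the starting volume | the fed solution adds 1.0 times the starting volume | the fed solution adds 1.0 times the starting volume |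
| time |  |  |  | 2.5 h | 1.2 h |

| run | time / h | monomer in chains / % |
|---|---|---|
| Saturday's | 0.250 | 79.5 |
| Saturday's | 0.833 | 79.5 |
| Saturday's | 1.33 | 79.2 |
| Saturday's | 2.00 | 81.5 |
| Saturday's | 3.00 | 83.6 |
| Tuesday's | 0.250 | 91.7 |
| Tuesday's | 0.417 | 91.1 |
| Tuesday's | 0.833 | 91.3 |
| Tuesday's | 1.50 | 91.4 |
| Tuesday's | 3.00 | 94.3 |
| Thursday's | 0.667 | 78.3 |
| Thursday's | 1.33 | 78.4 |
| Thursday's | 2.00 | 75.8 |
| Thursday's | 2.50 | 76.9 |
| Thursday's | 3.00 | 77.6 |

(each reading ± 1 percentage point)

- charges are per starting volume, the dose included; the dosed solution carries all of it
- the average divides the monomer in chains by the number of chains, living and dead together; two radicals that join make one chain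
- steps that have been proposed: initiator -> 2 initiating radical; free monomer + initiating radical -> growing radical + monomer in chains; 2 growing radical -> dead chain; free monomer + growing radical -> monomer in chains + growing radical; free monomer -> decomposition product
- the earlier runs do not show the number of chains; that part of a forecast is a guess

1. which of the two ends with the longer chains by the average number of monomer units in a chain (living and dead chains, two that joined counted as one) ("neither" if they lie within 10%) (epsilon / beta / neither)
2. average number of monomer units in a chain (living and dead chains, two that joined counted as one) at the end, epsilon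
3. average number of monomer units in a chain (living and dead chains, two that joined counted as one) at the end, beta

If pairwise loss of growing radical balances its supply from initiator, [growing radical] follows the square root of [initiator], and [initiator] falls exponentially. The rate of use of free monomer then integrates in closed form: the logarithm of charged over remaining free monomer grows as the square root of the initiator charged (dead-end polymerisation).

Saturday's first readings average 79.4% and Tuesday's 91.4%, at the same monomer charge. Scaled by that root to 0.2 mol%, they average 1.98. This is the exhaustion exponent, the logarithm of charged over remaining free monomer at the plateau.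

So I expected 86.2% in chains. Two initiating radicals per initiator and two growing radicals per chain make one chain per initiator, which is a guess the runs cannot test, and the length comes to 431.

Saturday's readings give 79.5% at 0.250 h and 83.6% at 3.00 h; that gap of 4.1 percentage points lies between two readings that each scatter by 1 point, and even taken whole it is less than the margin in relative terms, so I committed to neither.

The forecast gave neither, with 430 (210 to 900) for epsilon and 430 (210 to 1000) for beta, saying “Both runs should end much the same”.

The simulation gives 441 for epsilon and 441 for beta, so the answer is neither.

    initiator → 2 initiating radical (k = 0.00670 s⁻¹)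
    free monomer + initiating radical → growing radical + monomer in chains (k = 2.10 × 10⁷ M⁻¹ s⁻¹)
    2 growing radical → dead chain (k = 2.10 × 10⁸ M⁻¹ s⁻¹)
    free monomer + growing radical → monomer in chains + growing radical, rate k4*[growing radical]*[free monomer] (k = 1.80 × 10⁶ M⁻¹ s⁻¹)
    free monomer → decomposition product (k = 1.30 × 10⁻⁵ s⁻¹)

In beta at 1.20 h, initiator stood at 0% and dead chain at 5.00 × 10⁻⁴ mM, which is the initiator charge spread over starting volume plus feed, 5.00 × 10⁻⁴ mM. A neighbouring flask is beta with 0.08 mol% of initiator. The root scales the exponent to 1.25, which gives a length of 893, and that flask stands at 928.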